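**Retrosynthetic overview**
1. The plan rests on ring B. This resorcinol is joined to the rest of the molecule only through two neighbouring carbons: b1 on C3 of the inner dihydrofuran and b6 on the methine that bears the 2,4-dioxygenated phenyl group. The b1–b6 bond is also a bond of the seven-membered ring.
2. Both sp3 carbons can therefore carry alkynes (ethynyl on C3, ethoxyethynyl on the methine). A [2+2+2] cyclotrimerisation of this 1,8-diyne with ethoxyacetylene builds ring B and the seven-membered ring together, and only ether cleavage follows.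
3. Both alkynes are unmasked in one flask, one from a 1,1-dibromoalkene (from the C3 ester) and one from an ethyl ester through its ketene acetal phosphate. That ester comes from an Evans alkylation with the ring A benzylic bromide followed by Arndt–Eistert homologation.
4. The two dihydrofurans come from two successive dirhodium carbene C–H insertions into the two 4-methoxybenzyl ethers of a 2,6-dibrominated 3,5-dihydroxybenzyl alcohol. Both insertions have the same sense, and epimerising C3 (base) in one ring and C2 (acid) in the other gives the mirror-related trans pair.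
5. Ring order: ring A (bought), outer furan, inner furan, then ring B and the seven-membered ring at once.

Key step: step 19

Labels:
- Ring A is the central benzene. Its atoms are a1 (O of the inner furan), a2 (H), a3 (O of the outer furan), a4 (bears C3 of the outer furan), a5 (bears the CH2 group) and a6 (bears C3 of the inner furan).
- The inner furan is the dihydrofuran on a1/a6. The outer furan is the dihydrofuran on a3/a4, whose C3 bears the 3,5-dioxygenated phenyl group.
- Ring B atoms are b1 (on inner C3), b2 (H), b3 (O), b4 (H), b5 (O) and b6 (on the methine).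
- PMB = 4-methoxybenzyl. TBS = tert-butyldimethylsilyl.
- Rh2(R-PTAD)4 = dirhodium tetrakis[(R)-(1-adamantyl)(phthalimido)acetate]. Rh2(R-PTTL)4 = dirhodium tetrakis[N-phthaloyl-(R)-tert-leucinate].

Assumption: the R antipodes of both dirhodium catalysts are taken to give the (2S)-cis furans, by analogy with simple 2-benzyloxyaryl carbenes. If the sense is the opposite, the equally available S antipodes are used.

**Step 1**
Reactants: 1 3,5-dihydroxybenzyl alcohol; 2 4-methoxybenzyl chloride
Product: 3 3,5-bis(4-methoxybenzyloxy)benzyl alcohol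
Conditions: K2CO3, DMF, 50 °C
Reagents that add atoms: 4-methoxybenzyl chloride (2) COc1ccc(CCl)cc1
Why: Williamson ether synthesis in which K2CO3 deprotonates only the two phenols, so the benzylic alcohol stays free and the two benzyl carbons that later become C2 of both furans are installed.

**Step 2**
Reactants: 3 3,5-bis(4-methoxybenzyloxy)benzyl alcohol
Product: 4 2,6-dibromo-3,5-bis(4-methoxybenzyloxy)benzyl alcohol
Conditions: NBS (2.05 equiv), MeCN, 0 °C, dark
Reagents that add atoms: N-bromosuccinimide O=C1CCC(=O)N1Br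
Why: Electrophilic aromatic bromination; the two ring A positions ortho to one alkoxy group and para to the other are far more activated than the anisole rings and less crowded than the site between the ethers, so both bromines should enter next to the CH2OH group.

**Step 3**
Reactants: 4 2,6-dibromo-3,5-bis(4-methoxybenzyloxy)benzyl alcohol
Product: 5 TBS ether of 4
Conditions: TBSCl, imidazole, DMF, rt
Reagents that add atoms: tert-butyldimethylsilyl chloride CC(C)(C)[Si](C)(C)Cl
Why: Standard silylation that shields the benzylic oxygen from organolithiums, MnO2 and the rhodium carbenes.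

**Step 4**
Reactants: 5 TBS ether of 4; 6 3,5-dimethoxybenzonitrile
Product: 9 hydrazone of [3-bromo-2-(TBSO-methyl)-4,6-bis(PMB-oxy)phenyl] 3,5-dimethoxyphenyl ketone, via aryllithium 7 (not isolated), via N-H ketimine 8 (not isolated)
Conditions: n-BuLi (1.0 equiv), THF, −78 °C; 6, −78 to −60 °C; MeOH; N2H4·H2O, AcOH (cat.), EtOH, 70 °C
Reagents that add atoms: 3,5-dimethoxybenzonitrile (6) COc1cc(OC)cc(C#N)c1; hydrazine NN
Why: Bromine–lithium exchange on one of two equivalent bromides and 1,2-addition to the slim nitrile give an N-H ketimine, and transimination with hydrazine reaches the hydrazone of this di-ortho-substituted diaryl ketone more readily than condensation on the ketone itself (the low temperature holds back a 1,4 O-to-C silyl shift).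

**Step 5**
Reactants: 9 hydrazone
Product: 11 (2S,3R)-5-bromo-4-(TBSO-methyl)-3-(3,5-dimethoxyphenyl)-6-(PMB-oxy)-2-(4-methoxyphenyl)-2,3-dihydrobenzofuran (outer furan; cis), via diaryldiazomethane 10 (not isolated)
Conditions: MnO2, CH2Cl2, rt; filter; Rh2(R-PTAD)4 (1 mol %), CH2Cl2, 0 °C to rt
Reagents that add atoms: none
Why: Hydrazone dehydrogenation followed by intramolecular C–H insertion of the donor/donor dirhodium carbene into the activated ArO–CH2–Ar bond closes the five-membered ring cis-selectively, with the chiral carboxylate pocket setting C3 as R (kept to the end) and C2 as S (corrected in step 12).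

**Step 6**
Reactants: 11 outer-furan bromide; 12 dimethyl oxalate
Product: 14 methyl aryl glyoxylate (11 with C(O)CO2Me in place of Br), via aryllithium 13 (not isolated)
Conditions: n-BuLi, THF, −78 °C; cannulated into (CO2Me)2 (4 equiv), THF, −78 °C
Reagents that add atoms: dimethyl oxalate (12) COC(=O)C(=O)OC
Why: Bromine–lithium exchange outruns any deprotonation at −78 °C, and inverse addition to excess oxalate stops the acylation of the aryllithium at the keto ester.

**Step 7**
Reactants: 14 methyl aryl glyoxylate; 15 4-toluenesulfonohydrazide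
Product: 17 methyl aryldiazoacetate (11 with C(N2)CO2Me in place of Br), via tosylhydrazone 16 (not isolated)
Conditions: TsNHNH2, MeOH, 60 °C; DBU, CH2Cl2, rt
Reagents that add atoms: 4-toluenesulfonohydrazide (15) Cc1ccc(S(=O)(=O)NN)cc1
Why: Condensation on the activated keto group and base-induced loss of sulfinate (Bamford–Stevens reaction) is a standard route to aryldiazoacetates.

**Step 8**
Reactants: 17 methyl aryldiazoacetate
Product: 18 bis-furan methyl ester with cis inner furan (2S,3R; CO2Me on C3) and cis outer furan (2S,3R); CH2OTBS on a5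
Conditions: Rh2(R-PTTL)4 (1 mol %), toluene, −60 °C
Reagents that add atoms: none
Why: Intramolecular C–H insertion of the donor/acceptor dirhodium carbene into the remaining 4-methoxybenzyl ether gives the cis 2-aryl-3-carboxylate; the catalyst fixes inner C2 as S, in the same sense as step 5, and any trans isomer with that C2 configuration converges in step 9.

**Step 9**
Reactants: 18 cis,cis bis-furan ester
Product: 19 bis-furan methyl ester with trans inner furan (2S,3S) and cis outer furan (2S,3R)
Conditions: NaOMe (0.3 equiv), MeOH/THF, rt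
Reagents that add atoms: none
Why: Base epimerisation through the ester enolate moves inner C3 to the more stable trans arrangement (3S) and leaves C2 untouched, because ring opening would be a disfavoured reverse 5-endo-trig process.

**Step 10**
Reactants: 19 bis-furan methyl ester
Product: 20 bis-furan aldehyde (CHO on inner C3; inner 2S,3S; outer 2S,3R)
Conditions: i-Bu2AlH, CH2Cl2, −78 °C; KNaC4H4O6 aq
Reagents that add atoms: none
Why: Partial ester reduction in which the tetrahedral aluminium acetal persists at −78 °C and releases the aldehyde only on work-up.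

**Step 11**
Reactants: 20 bis-furan aldehyde
Product: 22 benzylic bromide with 2,2-dibromovinyl on inner C3 (inner 2S,3S; outer 2S,3R), via TBS dibromoalkene 21 (not isolated)
Conditions: CBr4 (3 equiv), PPh3 (6 equiv), CH2Cl2, 0 °C to rt
Reagents that add atoms: carbon tetrabromide BrC(Br)(Br)Br
Why: The non-basic Ramirez olefination (first half of the Corey–Fuchs sequence) spares the α-stereocentre, and the Ph3PBr2 formed along with the ylide performs the known direct exchange of a benzylic silyl ether for bromide.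

**Step 12**
Reactants: 22 benzylic bromide (outer furan cis)
Product: 23 benzylic bromide with both furans trans (inner 2S,3S; outer 2R,3R)
Conditions: CF3CO2H (10 vol %), CH2Cl2, 0 °C
Reagents that add atoms: none
Why: Acid-mediated epimerisation by reversible ionisation of the C2–O bond to the 4-methoxybenzyl cation lets the outer furan reclose as the more stable trans isomer (2R), while outer C3 and the already trans inner furan are unchanged; the step is placed here because no PMB or silyl ether is left.

**Step 13**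
Reactants: 24 2,4-dimethoxyphenylacetic acid; 25 (S)-4-benzyloxazolidin-2-one
Product: 27 (S)-4-benzyl-3-[(2,4-dimethoxyphenyl)acetyl]oxazolidin-2-one, via mixed pivalic anhydride 26 (not isolated)
Conditions: t-BuCOCl, Et3N, THF, −20 °C; LiCl, 25, rt
Reagents that add atoms: none
Why: N-acylation of the oxazolidinone through the mixed anhydride with LiCl activation is the standard preparation of Evans imides.

**Step 14**
Reactants: 27 Evans imide; 23 benzylic bromide
Product: 29 alkylated imide (new methine S; auxiliary 4S; furans unchanged), via sodium Z-enolate 28 (not isolated)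
Conditions: NaN(SiMe3)2, THF, −78 °C; 23, n-Bu4NI (cat.), −78 to −20 °C
Reagents that add atoms: none
Why: Evans asymmetric alkylation in which the chelated Z-enolate attacks the benzylic bromide from the face opposite the benzyl group of the (S)-auxiliary; this sets the methine as S, and iodide catalysis helps at the flanked benzylic carbon.

**Step 15**
Reactants: 29 alkylated imide
Product: 31 (S)-2-(2,4-dimethoxyphenyl)-3-(ring A core)propanoic acid, via peroxy acid 30 (not isolated)
Conditions: LiOH, H2O2, THF/H2O, 0 °C; Na2SO3 aq; 1 M HCl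
Reagents that add atoms: hydrogen peroxide OO
Why: Hydroperoxide attacks the exocyclic imide carbonyl selectively and without enolisation, so the α-aryl stereocentre is kept and the auxiliary is recovered.

**Step 16**
Reactants: 31 carboxylic acid
Product: 33 α-diazoketone (methine S), via mixed carbonic anhydride 32 (not isolated)
Conditions: i-BuOCOCl, N-methylmorpholine, THF, −20 °C; CH2N2, Et2O, 0 °C
Reagents that add atoms: diazomethane C=[N+]=[N-]
Why: First stage of the Arndt–Eistert homologation, with the mixed anhydride formed cold so that no ketene forms and no epimerisation occurs before acylation of diazomethane.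

**Step 17**
Reactants: 33 α-diazoketone
Product: 35 ethyl (R)-3-(2,4-dimethoxyphenyl)-4-(ring A core)butanoate, via ketene 34 (not isolated)
Conditions: AgO2CPh (10 mol %), Et3N, EtOH/THF, rt, dark
Reagents that add atoms: ethanol CCO
Why: In the silver-catalysed Wolff rearrangement the methine migrates with retention and ethanol traps the ketene, which places the stereocentre β to the carbonyl (safe from enolisation) and installs the ethoxy group of the later ynol ether.

**Step 18**
Reactants: 35 ethyl ester with dibromoalkene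
Product: 39 1,8-diyne (ethynyl on inner C3; ethoxyethynyl on the R methine; inner 2S,3S; outer 2R,3R), via lithium enolate 36 (not isolated), via ketene acetal phosphate 37 (not isolated), via lithium acetylide 38 (not isolated)
Conditions: LiN(i-Pr)2 (1.1 equiv), THF, −78 °C; ClP(O)(OEt)2 (1.05 equiv), −78 to −40 °C; t-BuLi (6 equiv), −100 to −78 °C; NH4Cl aq
Reagents that add atoms: none
Why: O-phosphorylation of the ester enolate gives the ketene acetal phosphate, and t-BuLi then drives two known alkyne-forming eliminations in one flask: the Corey–Fuchs bromine–lithium exchange with Fritsch–Buttenberg–Wiechell shift (fastest, and its acetylide charge shields the furan C3–H) and the β-elimination of phosphate to the 1-ethoxyalkyne.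

**Step 19**
Reactants: 39 1,8-diyne; 40 ethoxyacetylene
Product: 41 fully protected target (six methyl ethers; ethyl ethers on b3 and b5; methine S)
Conditions: [Rh(cod)2]BF4 (10 mol %), rac-BINAP (10 mol %), CH2Cl2, H2 (1 atm) then Ar; 39 (0.01 M); 40 (4 equiv) by syringe pump over 6 h, rt
Reagents that add atoms: ethoxyacetylene (40) C#COCC
Why: Proposed new method: cationic monovalent rhodium bound by BINAP should couple the two tethered alkynes oxidatively to a trivalent rhodacyclopentadiene, insert ethoxyacetylene and release the arene by reductive elimination; the closest known reaction types are the rhodium- or cobalt-catalysed [2+2+2] cocyclisation of arene-stiffened 1,8-diynes with monoalkynes and that of alkynyl ethers with 1,6-diynes, whereas an ynol ether terminus combined with a seven-membered tether ring has not been shown. The seven-membered ring closes in the oxidative coupling, when the two inner alkyne carbons (future b1 and b6) are joined, helped by three of the five tether atoms (C3, a6, a5) being held by ring A and the inner furan; ring B closes as the six-membered arene when the monoalkyne carbons bond to b2 and b5. No stereocentre is formed, and the neutral conditions at room temperature should leave the two propargylic methines and both furans unchanged. The step needs regioselective insertion: the metallacycle carries H at b2 and OEt at b5, so the substituted carbon of ethoxyacetylene should bond to the unhindered b2 and its CH to b5, which avoids four contiguous substituents and gives the 1,3-dioxygenated ring. It also needs chemoselectivity against self-trimerisation of ethoxyacetylene, which slow addition of the monoalkyne to dilute diyne and catalyst is meant to secure.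

**Step 20**
Reactants: 41 fully protected target
Product: 42 target CNP0154047.3
Conditions: BBr3 (20 equiv), CH2Cl2, −78 °C to rt; H2O
Reagents that add atoms: none
Why: Lewis acid ether cleavage removes methyl and ethyl aryl ethers alike, and any reversible opening of a furan at C2 can only return the stable trans isomer because no alkene or reachable nucleophilic carbon is present.

**Compound list**
1 | 3,5-dihydroxybenzyl alcohol | OCc1cc(O)cc(O)c1 | starting material
2 | 4-methoxybenzyl chloride | COc1ccc(CCl)cc1 | starting material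
3 | 3,5-bis(4-methoxybenzyloxy)benzyl alcohol | OCc1cc(OCc2ccc(OC)cc2)cc(OCc2ccc(OC)cc2)c1 | intermediate
4 | 2,6-dibromo-3,5-bis(4-methoxybenzyloxy)benzyl alcohol | OCc1c(Br)c(OCc2ccc(OC)cc2)cc(OCc2ccc(OC)cc2)c1Br | intermediate
5 | TBS ether of 4 | CC(C)(C)[Si](C)(C)OCc1c(Br)c(OCc2ccc(OC)cc2)cc(OCc2ccc(OC)cc2)c1Br | intermediate
6 | 3,5-dimethoxybenzonitrile | COc1cc(OC)cc(C#N)c1 | starting material
7 | aryllithium from 5 (Li in place of one Br) | CC(C)(C)[Si](C)(C)OCc1c([Li])c(OCc2ccc(OC)cc2)cc(OCc2ccc(OC)cc2)c1Br | intermediate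
8 | N-H ketimine | CC(C)(C)[Si](C)(C)OCc1c(Br)c(OCc2ccc(OC)cc2)cc(OCc2ccc(OC)cc2)c1C(=N)c1cc(OC)cc(OC)c1 | intermediate
9 | diaryl ketone hydrazone | CC(C)(C)[Si](C)(C)OCc1c(Br)c(OCc2ccc(OC)cc2)cc(OCc2ccc(OC)cc2)c1C(=NN)c1cc(OC)cc(OC)c1 | intermediate
10 | diaryldiazomethane | CC(C)(C)[Si](C)(C)OCc1c(Br)c(OCc2ccc(OC)cc2)cc(OCc2ccc(OC)cc2)c1C(=[N+]=[N-])c1cc(OC)cc(OC)c1 | intermediate
11 | outer-furan bromide, cis (2S,3R) | COc1ccc(COc2cc3c(c(CO[Si](C)(C)C(C)(C)C)c2Br)[C@@H](c2cc(OC)cc(OC)c2)[C@@H](c2ccc(OC)cc2)O3)cc1 | intermediate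
12 | dimethyl oxalate | COC(=O)C(=O)OC | starting material
13 | aryllithium from 11 | COc1ccc(COc2cc3c(c(CO[Si](C)(C)C(C)(C)C)c2[Li])[C@@H](c2cc(OC)cc(OC)c2)[C@@H](c2ccc(OC)cc2)O3)cc1 | intermediate
14 | methyl aryl glyoxylate | COc1ccc(COc2cc3c(c(CO[Si](C)(C)C(C)(C)C)c2C(=O)C(=O)OC)[C@@H](c2cc(OC)cc(OC)c2)[C@@H](c2ccc(OC)cc2)O3)cc1 | intermediate
15 | 4-toluenesulfonohydrazide | Cc1ccc(S(=O)(=O)NN)cc1 | starting material
16 | tosylhydrazone of 14 | COc1ccc(COc2cc3c(c(CO[Si](C)(C)C(C)(C)C)c2C(=NNS(=O)(=O)c2ccc(C)cc2)C(=O)OC)[C@@H](c2cc(OC)cc(OC)c2)[C@@H](c2ccc(OC)cc2)O3)cc1 | intermediate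
17 | methyl aryldiazoacetate | COc1ccc(COc2cc3c(c(CO[Si](C)(C)C(C)(C)C)c2C(=[N+]=[N-])C(=O)OC)[C@@H](c2cc(OC)cc(OC)c2)[C@@H](c2ccc(OC)cc2)O3)cc1 | intermediate
18 | bis-furan ester, inner cis (2S,3R), outer cis (2S,3R) | COc1ccc([C@H]2Oc3cc4c(c(CO[Si](C)(C)C(C)(C)C)c3[C@H]2C(=O)OC)[C@@H](c2cc(OC)cc(OC)c2)[C@@H](c2ccc(OC)cc2)O4)cc1 | intermediate
19 | bis-furan ester, inner trans (2S,3S), outer cis (2S,3R) | COc1ccc([C@H]2Oc3cc4c(c(CO[Si](C)(C)C(C)(C)C)c3[C@@H]2C(=O)OC)[C@@H](c2cc(OC)cc(OC)c2)[C@@H](c2ccc(OC)cc2)O4)cc1 | intermediate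
20 | bis-furan aldehyde | COc1ccc([C@H]2Oc3cc4c(c(CO[Si](C)(C)C(C)(C)C)c3[C@@H]2C=O)[C@@H](c2cc(OC)cc(OC)c2)[C@@H](c2ccc(OC)cc2)O4)cc1 | intermediate
21 | TBS ether with dibromoalkene | COc1ccc([C@H]2Oc3cc4c(c(CO[Si](C)(C)C(C)(C)C)c3[C@@H]2C=C(Br)Br)[C@@H](c2cc(OC)cc(OC)c2)[C@@H](c2ccc(OC)cc2)O4)cc1 | intermediate
22 | benzylic bromide with dibromoalkene, outer furan cis | COc1ccc([C@H]2Oc3cc4c(c(CBr)c3[C@@H]2C=C(Br)Br)[C@@H](c2cc(OC)cc(OC)c2)[C@@H](c2ccc(OC)cc2)O4)cc1 | intermediate
23 | benzylic bromide with dibromoalkene, both furans trans (inner 2S,3S; outer 2R,3R) | COc1ccc([C@H]2Oc3cc4c(c(CBr)c3[C@@H]2C=C(Br)Br)[C@@H](c2cc(OC)cc(OC)c2)[C@H](c2ccc(OC)cc2)O4)cc1 | intermediate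
24 | 2,4-dimethoxyphenylacetic acid | COc1ccc(CC(=O)O)c(OC)c1 | starting material
25 | (S)-4-benzyloxazolidin-2-one | O=C1N[C@@H](Cc2ccccc2)CO1 | starting material
26 | mixed pivalic anhydride | COc1ccc(CC(=O)OC(=O)C(C)(C)C)c(OC)c1 | intermediate
27 | (S)-4-benzyl-3-[(2,4-dimethoxyphenyl)acetyl]oxazolidin-2-one | COc1ccc(CC(=O)N2[C@@H](Cc3ccccc3)COC2=O)c(OC)c1 | intermediate
28 | sodium Z-enolate of 27 | [Na+].[O-]/C(=C\c1ccc(OC)cc1OC)N1[C@@H](Cc2ccccc2)COC1=O | intermediate
29 | alkylated imide (methine S) | COc1ccc([C@H]2Oc3cc4c(c(C[C@@H](c5ccc(OC)cc5OC)C(=O)N5[C@@H](Cc6ccccc6)COC5=O)c3[C@@H]2C=C(Br)Br)[C@@H](c2cc(OC)cc(OC)c2)[C@H](c2ccc(OC)cc2)O4)cc1 | intermediate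
30 | peroxy acid | COc1ccc([C@H]2Oc3cc4c(c(C[C@@H](c5ccc(OC)cc5OC)C(=O)OO)c3[C@@H]2C=C(Br)Br)[C@@H](c2cc(OC)cc(OC)c2)[C@H](c2ccc(OC)cc2)O4)cc1 | intermediate
31 | carboxylic acid (methine S) | COc1ccc([C@H]2Oc3cc4c(c(C[C@@H](c5ccc(OC)cc5OC)C(=O)O)c3[C@@H]2C=C(Br)Br)[C@@H](c2cc(OC)cc(OC)c2)[C@H](c2ccc(OC)cc2)O4)cc1 | intermediate
32 | mixed isobutyl carbonic anhydride | COc1ccc([C@H]2Oc3cc4c(c(C[C@@H](c5ccc(OC)cc5OC)C(=O)OC(=O)OCC(C)C)c3[C@@H]2C=C(Br)Br)[C@@H](c2cc(OC)cc(OC)c2)[C@H](c2ccc(OC)cc2)O4)cc1 | intermediate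
33 | α-diazoketone | COc1ccc([C@H]2Oc3cc4c(c(C[C@@H](c5ccc(OC)cc5OC)C(=O)C=[N+]=[N-])c3[C@@H]2C=C(Br)Br)[C@@H](c2cc(OC)cc(OC)c2)[C@H](c2ccc(OC)cc2)O4)cc1 | intermediate
34 | ketene | COc1ccc([C@H]2Oc3cc4c(c(C[C@@H](c5ccc(OC)cc5OC)C=C=O)c3[C@@H]2C=C(Br)Br)[C@@H](c2cc(OC)cc(OC)c2)[C@H](c2ccc(OC)cc2)O4)cc1 | intermediate
35 | homologated ethyl ester (methine R) | COc1ccc([C@H]2Oc3cc4c(c(C[C@@H](c5ccc(OC)cc5OC)CC(=O)OCC)c3[C@@H]2C=C(Br)Br)[C@@H](c2cc(OC)cc(OC)c2)[C@H](c2ccc(OC)cc2)O4)cc1 | intermediate
36 | lithium enolate of 35 | COc1ccc([C@H]2Oc3cc4c(c(C[C@@H](c5ccc(OC)cc5OC)C=C([O-])OCC)c3[C@@H]2C=C(Br)Br)[C@@H](c2cc(OC)cc(OC)c2)[C@H](c2ccc(OC)cc2)O4)cc1.[Li+] | intermediate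
37 | ketene acetal diethyl phosphate (alkene geometry not fixed) | COc1ccc([C@H]2Oc3cc4c(c(C[C@@H](c5ccc(OC)cc5OC)C=C(OCC)OP(=O)(OCC)OCC)c3[C@@H]2C=C(Br)Br)[C@@H](c2cc(OC)cc(OC)c2)[C@H](c2ccc(OC)cc2)O4)cc1 | intermediate
38 | lithium acetylide of 39 | COc1ccc([C@H]2Oc3cc4c(c(C[C@@H](c5ccc(OC)cc5OC)C#COCC)c3[C@@H]2C#C[Li])[C@@H](c2cc(OC)cc(OC)c2)[C@H](c2ccc(OC)cc2)O4)cc1 | intermediate
39 | 1,8-diyne (key-step precursor) | COc1ccc([C@H]2Oc3cc4c(c(C[C@@H](c5ccc(OC)cc5OC)C#COCC)c3[C@@H]2C#C)[C@@H](c2cc(OC)cc(OC)c2)[C@H](c2ccc(OC)cc2)O4)cc1 | intermediate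
40 | ethoxyacetylene | C#COCC | starting material
41 | fully protected target (key-step product) | COc1ccc([C@H]2Oc3cc4c(c5c3[C@@H]2c2cc(OCC)cc(OCC)c2[C@H](c2ccc(OC)cc2OC)C5)[C@@H](c2cc(OC)cc(OC)c2)[C@H](c2ccc(OC)cc2)O4)cc1 | intermediate
42 | CNP0154047.3 | Oc1ccc([C@H]2Oc3cc4c(c5c3[C@@H]2c2cc(O)cc(O)c2[C@H](c2ccc(O)cc2O)C5)[C@@H](c2cc(O)cc(O)c2)[C@H](c2ccc(O)cc2)O4)cc1 | target

**Totals**
Total step count: 20. Longest linear sequence: 19 (steps 1–12 and 14–20).

**Steps most likely to fail**

1. Step 19.
   - Risk: closure of the seven-membered metallacycle may be outrun by self-trimerisation of ethoxyacetylene or by its pairwise coupling with one alkyne of the diyne. The insertion may also lose its regiochemical bias.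
   - Fallback: it sets out from 39 and uses a monoalkyne that cannot trimerise and has no regiochemistry, with the b3 oxygen brought in afterwards. The known cobalt-mediated cocyclisation of an α,ω-diyne with bis(trimethylsilyl)acetylene (CpCo(C2H4)2, neat alkyne/THF, rt) should give the b3,b4-bis(trimethylsilyl) arene F1.
   - CF3CO2H then removes, by ipso-protonation, the silyl group on b4, which is activated by the ortho ethoxy group and strained by its silyl neighbour. This leaves the b3-monosilyl arene F2.
   - BBr3 cleaves all ethers and replaces the remaining silyl group by boron (ipso-borodesilylation). Hydrolysis gives the polyphenol boronic acid F3, which NaBO3·4H2O oxidises to the phenol. The route is rejoined at 42.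

2. Step 18.
   - Risk: the vinyl anion of the ketene acetal phosphate may undergo migration of phosphorus from oxygen to carbon, or the base may attack phosphorus or metalate elsewhere, instead of causing β-elimination.
   - Fallback: it sets out from diazoketone 33 and makes the ynol ether through an enol triflate, which eliminates with a much weaker base. Rh2(OAc)4-catalysed O–H insertion with ethanol gives the α-ethoxy ketone F4.
   - Chelation-guided enolisation towards the CH2OEt side (LiN(SiMe3)2, PhNTf2, THF, −78 °C) gives the Z enol triflate F5.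
   - KOt-Bu at −78 °C effects anti elimination of triflate and also dehydrobrominates the dibromoalkene, giving the bromoalkyne ynol ether F6.
   - Bromine–lithium exchange (t-BuLi, −78 °C) and protonation return to the route at 39.

3. Step 14.
   - Risk: SN2 displacement at a benzylic carbon flanked by two substituted furan carbons may be so slow that the imide enolate decomposes first.
   - Fallback: it sets out from 23 and forms the carbon–carbon bond at an sp2 centre, with the stereocentre set by hydrogenation. A Michaelis–Arbuzov reaction with P(OEt)3 gives the benzylic phosphonate F7.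
   - Horner–Wadsworth–Emmons olefination with ethyl (2,4-dimethoxyphenyl)glyoxylate gives, after separation of the geometric isomers, the E α-aryl acrylate F8. LiOH hydrolysis then gives the acrylic acid F9.
   - Asymmetric hydrogenation of this α-aryl cinnamic acid uses [Ir(cod)(SIPHOX)][B(3,5-(CF3)2C6H3)4], H2 and Et3N, with the ligand antipode that gives the S acid. The route is rejoined at 31.

**Further compounds**
F1 | step 19 | b3,b4-bis(trimethylsilyl) b5-ethoxy arene | COc1ccc([C@H]2Oc3cc4c(c5c3[C@@H]2c2cc([Si](C)(C)C)c([Si](C)(C)C)c(OCC)c2[C@H](c2ccc(OC)cc2OC)C5)[C@@H](c2cc(OC)cc(OC)c2)[C@H](c2ccc(OC)cc2)O4)cc1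
F2 | step 19 | b3-trimethylsilyl b5-ethoxy arene | COc1ccc([C@H]2Oc3cc4c(c5c3[C@@H]2c2cc([Si](C)(C)C)cc(OCC)c2[C@H](c2ccc(OC)cc2OC)C5)[C@@H](c2cc(OC)cc(OC)c2)[C@H](c2ccc(OC)cc2)O4)cc1
F3 | step 19 | polyphenol b3-boronic acid | Oc1ccc([C@H]2Oc3cc4c(c5c3[C@@H]2c2cc(B(O)O)cc(O)c2[C@H](c2ccc(O)cc2O)C5)[C@@H](c2cc(O)cc(O)c2)[C@H](c2ccc(O)cc2)O4)cc1
F4 | step 18 | α-ethoxy ketone (methine S) | COc1ccc([C@H]2Oc3cc4c(c(C[C@@H](c5ccc(OC)cc5OC)C(=O)COCC)c3[C@@H]2C=C(Br)Br)[C@@H](c2cc(OC)cc(OC)c2)[C@H](c2ccc(OC)cc2)O4)cc1
F5 | step 18 | Z enol triflate | COc1ccc([C@H]2Oc3cc4c(c(C[C@@H](c5ccc(OC)cc5OC)/C(OS(=O)(=O)C(F)(F)F)=C/OCC)c3[C@@H]2C=C(Br)Br)[C@@H](c2cc(OC)cc(OC)c2)[C@H](c2ccc(OC)cc2)O4)cc1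
F6 | step 18 | bromoalkyne ynol ether | COc1ccc([C@H]2Oc3cc4c(c(C[C@@H](c5ccc(OC)cc5OC)C#COCC)c3[C@@H]2C#CBr)[C@@H](c2cc(OC)cc(OC)c2)[C@H](c2ccc(OC)cc2)O4)cc1
F7 | step 14 | diethyl benzylic phosphonate | COc1ccc([C@H]2Oc3cc4c(c(CP(=O)(OCC)OCC)c3[C@@H]2C=C(Br)Br)[C@@H](c2cc(OC)cc(OC)c2)[C@H](c2ccc(OC)cc2)O4)cc1
F8 | step 14 | ethyl E α-aryl acrylate | COc1ccc([C@H]2Oc3cc4c(c(/C=C(\c5ccc(OC)cc5OC)C(=O)OCC)c3[C@@H]2C=C(Br)Br)[C@@H](c2cc(OC)cc(OC)c2)[C@H](c2ccc(OC)cc2)O4)cc1
F9 | step 14 | E α-aryl acrylic acid | COc1ccc([C@H]2Oc3cc4c(c(/C=C(\c5ccc(OC)cc5OC)C(=O)O)c3[C@@H]2C=C(Br)Br)[C@@H](c2cc(OC)cc(OC)c2)[C@H](c2ccc(OC)cc2)O4)cc1
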